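Readings and results were generated by integration with made-up constants; scatter was added.

In the epsilon run target makes up 26.1 % of the product formed up to 12.0 h, but 10.8 % of what forms from then to 25.0 h, so in this run late product is poorer in target than early product. I call this second number the late share: of the product added over a late span of a run, the part that is target. It is a reading and carries the scatter.

all flasks: starting material 0.20 M

| flask | other conformer | solid reagent | temperature | remark | time |
|---|---|---|---|---|---|
| beta | 0.025 M | 0.19 M | 89 °C | run made earlier |  |
| epsilon | 0.038 M | 0.19 M | 97 °C | run made earlier |  |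
| teal | 0.0500 M | 0.190 M | 85 °C |  | 50 h |
| red | 0.0500 M | 0.190 M |  | at 85 °C until 25 h, from then on at 100 °C | 50 h |
| grey | 0.0500 M | 0.190 M | 100 °C |  | 50 h |

| run | time / h | target / % | isomer of the product / % |
|---|---|---|---|
| beta | 4.00 | 1.4 | 2.4 |
| beta | 6.00 | 2.9 | 4.8 |
| beta | 10.0 | 5.0 | 10.1 |
| beta | 15.0 | 6.7 | 12.7 |
| beta | 20.0 | 9.5 | 16.3 |
| beta | 30.0 | 10.9 | 20.5 |
| beta | 48.0 | 10.3 | 25.9 |
| epsilon | 1.33 | 0.5 | 1.1 |
| epsilon | 4.00 | 2.7 | 5.5 |
| epsilon | 8.00 | 4.7 | 11.6 |
| epsilon | 12.0 | 5.9 | 16.7 |
| epsilon | 15.0 | 6.1 | 19.8 |
| epsilon | 20.0 | 6.7 | 23.8 |
| epsilon | 25.0 | 7.1 | 26.6 |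

(scatter of a reading: 0.5 percentage points)

- solid, in amounts per volume of the solution: solid reagent
- the analysis behind the earlier runs scatters by 0.5 percentage points, standard deviation
- at the start none of the solid reagent is in solution
- in a conversion other conformer counts as not yet reacted

1. the flask that comes out highest in share of target in all that became target or isomer of the product, or "all alike" when all lie within 1.5 percentage points (teal / red / grey / all alike)
2. share of target in all that became target or isomer of the product, teal
3. share of target in all that became target or isomer of the product, red
4. share of target in all that became target or isomer of the product, grey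

I keep the books for red on the solid reagent, assuming that each mole of target or isomer of the product takes one mole of it. At 0.190 M, against 0.250 M of starting material and other conformer together, it is the limiting reagent. The first entry is red's cool half, for which I put the percentages of the beta run at 30.0 h on red's charge: by this estimate target takes 0.0272 M and isomer of the product 0.0513 M, so 58.7 % of the solid reagent's charge stays unbooked. The second entry is red's hot half, for which I book the epsilon span, 0.0278 M, though that span is shorter than the hot half, and I split it between target and isomer of the product by the late share. The books close at 0.0302 M of target and 0.0760 M of isomer, with 44.1 % unbooked, so my red is 28.5 %. From the last readings I take teal as 28.5 % from the beta run and grey as 21.1 % from the epsilon run, which puts teal and red within the margin of 1.5 percentage points.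

The forecast differs: it names teal as highest, with teal 46 %, red 31 % and grey 14 %, so its teal stands above mine. Its ground is that “Target levels off as the conformer pool is used up, whereas isomer keeps growing”.

Red gives 11.1 %, below teal, the highest at 26.9 %, and above grey at 9.02 %.

starting material ⇌ other conformer (K = 0.190, k = 0.0290 /h, Ea = 129 kJ/mol, ΔH = −21.0 kJ/mol); starting material + partner ⇌ target (K = 2.60 /M, k = 0.620 /M/h, Ea = 97.0 kJ/mol, ΔH = −11.0 kJ/mol); partner + other conformer → isomer of the product (k = 5.80 /M/h, Ea = 60.0 kJ/mol); solid reagent ⇌ partner, rate k4*(cs4 - [partner]) while solid is left; crystals form when [partner] > cs4 (solubility = 0.0930 M, k = 0.160 /h); starting material ⇌ dormant form (K = 1.50, k = 0.0540 /h, Ea = 122 kJ/mol, ΔH = 24.0 kJ/mol); (constants at 100 °C) In red, target falls from 8.36 % at 25.0 h to 4.98 % at 50.0 h, while isomer of the product climbs from 22.3 % to 40.0 %. Red's late share over those hours is therefore −23.7 %, negative where I had booked 10.8 %. Teal, held at 85 °C, has a late share of 25.4 % over the same hours.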